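Assumption: side-chain carbons are labelled as in bisabolanes (C7 = ring-bound alkene carbon, C14 = its CH2, C8 = CH–O-angelate, C9 = CH2, C10 = CH–OH, C11 = CMe2OH); ring locants are those of 7-oxabicyclo[4.1.0]heptane. Angelate = (2Z)-2-methylbut-2-enoate.

## Retrosynthetic overview

1. Target ⇐ regioselective C8–O angeloylation of an anti-8,10-diol; C8 is set by C10–OH-directed (Evans–Saksena) reduction of a β-hydroxy enone.
2. β-Hydroxy enone ⇐ C7–C8 bond by a visible-light nickel/hydrogen-atom-transfer coupling of a ring alkenyl triflate with the anomeric C–H of a lactol made from L-malic acid (carries C8–C11 and the C10 stereocentre).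
3. Alkenyl triflate ⇐ methyl ketone ⇐ ozonolysis of the isopropenyl group of the fully functionalised carvone ring.
4. Ring ⇐ (R)-carvone: α′-oxygenation (trans), Mitsunobu inversion with angelic acid (cis), Luche reduction, hydroxyl-directed epoxidation, acetylation.
5. Ring order: the cyclohexane is bought in carvone; the oxirane (step 4) is the only ring formed and kept; the lactol ring of the side-chain piece is opened after the coupling.

## Route

Step 1
Reactants: 1 (R)-(−)-carvone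
Product: 3 (5S,6S)-6-hydroxy-2-methyl-5-(prop-1-en-2-yl)cyclohex-2-en-1-one (trans-6-hydroxycarvone), via lithium dienolate 2 (not isolated)
Conditions: LiN(iPr)2, THF, −78 °C; then O2, P(OEt)3, −78 °C; aq. NH4Cl
Reagents that add atoms: dioxygen, O=O
Why: Kinetic α′-deprotonation gives the cross-conjugated dienolate, which is oxygenated (enolate oxidation, hydroperoxide reduced in situ by the phosphite) on the face anti to the neighbouring isopropenyl group, so the new C6–OH is trans to it.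

Step 2
Reactants: 3 (5S,6S)-6-hydroxy-2-methyl-5-(prop-1-en-2-yl)cyclohex-2-en-1-one
Product: 4 (1R,6S)-3-methyl-2-oxo-6-(prop-1-en-2-yl)cyclohex-3-en-1-yl (2Z)-2-methylbut-2-enoate (ester cis to isopropenyl)
Conditions: angelic acid, PPh3, DIAD, toluene, 0 °C to rt
Reagents that add atoms: angelic acid, C/C=C(/C)C(=O)O
Why: Mitsunobu esterification displaces the α-keto oxyphosphonium by SN2 with inversion, which places the angelate cis to the C6 side chain and leaves the Z-alkene of the acid untouched.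

Step 3
Reactants: 4 (1R,6S)-3-methyl-2-oxo-6-(prop-1-en-2-yl)cyclohex-3-en-1-yl (2Z)-2-methylbut-2-enoate
Product: 5 (1R,2S,6S)-2-hydroxy-3-methyl-6-(prop-1-en-2-yl)cyclohex-3-en-1-yl (2Z)-2-methylbut-2-enoate (all-cis)
Conditions: NaBH4, CeCl3·7H2O, MeOH, −78 °C
Reagents that add atoms: none
Why: Luche 1,2-reduction; hydride adds axially, anti to the pseudo-axial α-angeloyloxy group (Felkin–Anh and steric control agree, as in cis-carveol formation from carvone), giving the alcohol cis to the ester and to the side chain.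

Step 4
Reactants: 5 (1R,2S,6S)-2-hydroxy-3-methyl-6-(prop-1-en-2-yl)cyclohex-3-en-1-yl (2Z)-2-methylbut-2-enoate
Product: 6 (1R,2R,3R,4S,6S)-2-hydroxy-1-methyl-4-(prop-1-en-2-yl)-7-oxabicyclo[4.1.0]heptan-3-yl (2Z)-2-methylbut-2-enoate
Conditions: VO(acac)2 (3 mol%), t-BuOOH, CH2Cl2, 0 °C to rt
Reagents that add atoms: tert-butyl hydroperoxide, CC(C)(C)OO
Why: Hydroxyl-directed vanadium-catalysed epoxidation delivers oxygen to the trisubstituted ring alkene syn to the allylic OH and ignores the isopropenyl and angelate alkenes.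

Step 5
Reactants: 6 (1R,2R,3R,4S,6S)-2-hydroxy-1-methyl-4-(prop-1-en-2-yl)-7-oxabicyclo[4.1.0]heptan-3-yl (2Z)-2-methylbut-2-enoate
Product: 7 (1S,2R,3R,4S,6S)-2-acetoxy-1-methyl-4-(prop-1-en-2-yl)-7-oxabicyclo[4.1.0]heptan-3-yl (2Z)-2-methylbut-2-enoate
Conditions: Ac2O, pyridine, DMAP (cat.), CH2Cl2, 0 °C to rt
Reagents that add atoms: acetic anhydride, CC(=O)OC(C)=O
Why: DMAP-catalysed acetylation of the secondary epoxy alcohol is fast enough to outrun acyl migration or Payne rearrangement, and no stereocentre is touched.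

Step 6
Reactants: 7 (1S,2R,3R,4S,6S)-2-acetoxy-1-methyl-4-(prop-1-en-2-yl)-7-oxabicyclo[4.1.0]heptan-3-yl (2Z)-2-methylbut-2-enoate
Product: 9 (1S,2R,3R,4R,6S)-2-acetoxy-4-acetyl-1-methyl-7-oxabicyclo[4.1.0]heptan-3-yl (2Z)-2-methylbut-2-enoate, via secondary ozonide 8 (not isolated)
Conditions: O3, CH2Cl2, −78 °C (Sudan Red 7B end-point); then Me2S, −78 °C to rt
Reagents that add atoms: ozone, [O-][O+]=O
Why: Ozonolysis; ozone reacts far faster with the electron-rich 1,1-disubstituted alkene than with the conjugated angelate, and neutral reductive work-up gives the methyl ketone without epimerising C4.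

Step 7
Reactants: 9 (1S,2R,3R,4R,6S)-2-acetoxy-4-acetyl-1-methyl-7-oxabicyclo[4.1.0]heptan-3-yl (2Z)-2-methylbut-2-enoate
Product: 11 (1S,2R,3R,4R,6S)-2-acetoxy-1-methyl-4-[1-(trifluoromethylsulfonyloxy)ethenyl]-7-oxabicyclo[4.1.0]heptan-3-yl (2Z)-2-methylbut-2-enoate, via potassium enolate 10 (not isolated)
Conditions: KN(SiMe3)2, THF, −78 °C (ketone added to base); then Comins' reagent, −78 to −40 °C
Reagents that add atoms: Comins' reagent, O=S(=O)(N(c1ccc(Cl)cn1)S(=O)(=O)C(F)(F)F)C(F)(F)F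
Why: Kinetic enol triflate formation; the bulky amide removes a methyl proton in preference to the hindered tertiary C4–H, and O-sulfonylation at low temperature traps the terminal enolate before it can equilibrate.

Step 8
Reactants: 12 L-malic acid [(S)-2-hydroxybutanedioic acid]
Product: 13 (S)-2-(2,2-dimethyl-5-oxo-1,3-dioxolan-4-yl)acetic acid
Conditions: 2,2-dimethoxypropane, TsOH·H2O (cat.), rt
Reagents that add atoms: 2,2-dimethoxypropane, COC(C)(C)OC
Why: Acid-catalysed acetonide formation ties up only the α-hydroxy acid unit as the five-membered dioxolanone and leaves the β-carboxyl free; the stereocentre is not involved.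

Step 9
Reactants: 13 (S)-2-(2,2-dimethyl-5-oxo-1,3-dioxolan-4-yl)acetic acid
Product: 15 (4S)-4-hydroxy-5,5-dimethyloxolan-2-one, via dihydroxy acid 14 (not isolated)
Conditions: MeMgBr (5 equiv), THF, −20 °C to rt; then 2 M HCl, rt
Reagents that add atoms: methylmagnesium bromide, C[Mg]Br
Why: Grignard double addition; the acid is protected in situ as its unreactive carboxylate while the activated dioxolanone carbonyl takes up two methyl groups, and acidification lactonises the new tertiary alcohol onto the acid with the C–O stereocentre untouched.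

Step 10
Reactants: 15 (4S)-4-hydroxy-5,5-dimethyloxolan-2-one
Product: 16 (4S)-5,5-dimethyloxolane-2,4-diol (lactol, anomer mixture)
Conditions: iBu2AlH (2.2 equiv), CH2Cl2, −78 °C; aq. potassium sodium tartrate
Reagents that add atoms: none
Why: Partial lactone reduction; the first equivalent is consumed by the free OH and the second stops at the aluminium hemiacetal, which is stable at −78 °C.

Step 11
Reactants: 11 (1S,2R,3R,4R,6S)-2-acetoxy-1-methyl-4-[1-(trifluoromethylsulfonyloxy)ethenyl]-7-oxabicyclo[4.1.0]heptan-3-yl (2Z)-2-methylbut-2-enoate; 16 (4S)-5,5-dimethyloxolane-2,4-diol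
Product: 19 (1S,2R,3R,4S,6S)-2-acetoxy-4-[(5S)-5,6-dihydroxy-6-methyl-3-oxohept-1-en-2-yl]-1-methyl-7-oxabicyclo[4.1.0]heptan-3-yl (2Z)-2-methylbut-2-enoate, via bis-silylated lactol 17 (not isolated), via silyl ketal 18 (not isolated)
Conditions: 16 (3 equiv), (Me3Si)2NH, Me3SiCl (cat.), MeCN, rt, evaporate; then 11, Ir[dF(CF3)ppy]2(dtbbpy)PF6 (2 mol%), NiBr2·glyme (10 mol%), 4,4′-di-tert-butyl-2,2′-bipyridine (12 mol%), quinuclidine (20 mol%), K2CO3, 1,4-dioxane, 450 nm LEDs, rt; then citric acid, MeOH/H2O, 0 °C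
Reagents that add atoms: none
Why: Proposed new method: the quinuclidinium radical cation made by the excited iridium photocatalyst abstracts the hydridic anomeric C–H of 17, the resulting α,α-dioxygenated radical is captured by the alkenyl–nickel species formed from 11 and zerovalent nickel, and reductive elimination forges C7–C8 as silyl ketal 18 (a masked ketone that cannot act as a radical acceptor or undergo C–O coupling), which mild acid opens to the β-hydroxy enone with the malic-acid-derived C10 centre untouched; the closest known reactions are nickel/photoredox/hydrogen-atom-transfer formyl C–H arylation and alkenylation of aldehydes and α-oxy C–H arylation of ethers and acetals.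

Step 12
Reactants: 19 (1S,2R,3R,4S,6S)-2-acetoxy-4-[(5S)-5,6-dihydroxy-6-methyl-3-oxohept-1-en-2-yl]-1-methyl-7-oxabicyclo[4.1.0]heptan-3-yl (2Z)-2-methylbut-2-enoate
Product: 20 (1S,2R,3R,4S,6S)-2-acetoxy-1-methyl-4-[(3S,5S)-3,5,6-trihydroxy-6-methylhept-1-en-2-yl]-7-oxabicyclo[4.1.0]heptan-3-yl (2Z)-2-methylbut-2-enoate
Conditions: Me4NBH(OAc)3 (5 equiv), MeCN/AcOH (1:1), −30 to −20 °C
Reagents that add atoms: none
Why: Evans–Saksena reduction; the C10 hydroxyl binds the acetoxyborohydride and delivers hydride intramolecularly through a chair transition state to the acid-activated enone carbonyl (1,2-mode), giving the 1,3-anti diol and hence 8S from the bought 10S centre.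

Step 13
Reactants: 20 (1S,2R,3R,4S,6S)-2-acetoxy-1-methyl-4-[(3S,5S)-3,5,6-trihydroxy-6-methylhept-1-en-2-yl]-7-oxabicyclo[4.1.0]heptan-3-yl (2Z)-2-methylbut-2-enoate
Product: 23 CNP0221749.1 [(1S,2R,3R,4S,6S)-2-acetoxy-4-[(3S,5S)-5,6-dihydroxy-6-methyl-3-{[(2Z)-2-methylbut-2-enoyl]oxy}hept-1-en-2-yl]-1-methyl-7-oxabicyclo[4.1.0]heptan-3-yl (2Z)-2-methylbut-2-enoate], via phenylboronate 21 (not isolated), via angeloylated phenylboronate 22 (not isolated)
Conditions: PhB(OH)2 (1.1 equiv), 4 Å MS, toluene, rt; then preformed angelic acid/2,4,6-trichlorobenzoyl chloride/Et3N mixed anhydride (3 equiv), DMAP (0.2 equiv), toluene, 40–60 °C; then pinacol, rt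
Reagents that add atoms: angelic acid, C/C=C(/C)C(=O)O
Why: Yamaguchi-type mixed-anhydride angeloylation (conditions known to keep the Z geometry) acylates the only unmasked reactive hydroxyl, because the C10–OH is tied up in the transient phenylboronate and the C11–OH is tertiary; transesterification with pinacol then frees the 10,11-diol under neutral conditions.

## Compound list

1 | (R)-(−)-carvone, (5R)-2-methyl-5-(prop-1-en-2-yl)cyclohex-2-en-1-one | C=C(C)[C@@H]1CC=C(C)C(=O)C1 | starting material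
2 | lithium (3R)-6-methyl-3-(prop-1-en-2-yl)cyclohexa-1,5-dien-1-olate (cross-conjugated dienolate of 1; not isolated) | C=C(C)[C@@H]1CC=C(C)C(O[Li])=C1 | intermediate
3 | (5S,6S)-6-hydroxy-2-methyl-5-(prop-1-en-2-yl)cyclohex-2-en-1-one (OH trans to isopropenyl) | C=C(C)[C@@H]1CC=C(C)C(=O)[C@H]1O | intermediate
4 | (1R,6S)-3-methyl-2-oxo-6-(prop-1-en-2-yl)cyclohex-3-en-1-yl (2Z)-2-methylbut-2-enoate (ester cis to isopropenyl) | C=C(C)[C@@H]1CC=C(C)C(=O)[C@@H]1OC(=O)/C(C)=C\C | intermediate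
5 | (1R,2S,6S)-2-hydroxy-3-methyl-6-(prop-1-en-2-yl)cyclohex-3-en-1-yl (2Z)-2-methylbut-2-enoate (all-cis) | C=C(C)[C@@H]1CC=C(C)[C@H](O)[C@@H]1OC(=O)/C(C)=C\C | intermediate
6 | (1R,2R,3R,4S,6S)-2-hydroxy-1-methyl-4-(prop-1-en-2-yl)-7-oxabicyclo[4.1.0]heptan-3-yl (2Z)-2-methylbut-2-enoate | C=C(C)[C@@H]1C[C@@H]2O[C@]2(C)[C@H](O)[C@@H]1OC(=O)/C(C)=C\C | intermediate
7 | (1S,2R,3R,4S,6S)-2-acetoxy-1-methyl-4-(prop-1-en-2-yl)-7-oxabicyclo[4.1.0]heptan-3-yl (2Z)-2-methylbut-2-enoate | C=C(C)[C@@H]1C[C@@H]2O[C@]2(C)[C@H](OC(C)=O)[C@@H]1OC(=O)/C(C)=C\C | intermediate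
8 | secondary ozonide of 7: 3-methyl-1,2,4-trioxolan-3-yl group in place of isopropenyl, epimer mixture at the trioxolane carbon (not isolated) | CC1(OCOO1)[C@@H]1C[C@@H]2O[C@]2(C)[C@H](OC(C)=O)[C@@H]1OC(=O)/C(C)=C\C | intermediate
9 | (1S,2R,3R,4R,6S)-2-acetoxy-4-acetyl-1-methyl-7-oxabicyclo[4.1.0]heptan-3-yl (2Z)-2-methylbut-2-enoate | CC(=O)[C@@H]1C[C@@H]2O[C@]2(C)[C@H](OC(C)=O)[C@@H]1OC(=O)/C(C)=C\C | intermediate
10 | terminal potassium enolate of 9 (not isolated) | C=C(O[K])[C@@H]1C[C@@H]2O[C@]2(C)[C@H](OC(C)=O)[C@@H]1OC(=O)/C(C)=C\C | intermediate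
11 | (1S,2R,3R,4R,6S)-2-acetoxy-1-methyl-4-[1-(trifluoromethylsulfonyloxy)ethenyl]-7-oxabicyclo[4.1.0]heptan-3-yl (2Z)-2-methylbut-2-enoate | C=C(OS(=O)(=O)C(F)(F)F)[C@@H]1C[C@@H]2O[C@]2(C)[C@H](OC(C)=O)[C@@H]1OC(=O)/C(C)=C\C | intermediate
12 | L-malic acid, (S)-2-hydroxybutanedioic acid | OC(=O)C[C@H](O)C(=O)O | starting material
13 | (S)-2-(2,2-dimethyl-5-oxo-1,3-dioxolan-4-yl)acetic acid | OC(=O)C[C@H]1C(=O)OC(C)(C)O1 | intermediate
14 | (S)-3,4-dihydroxy-4-methylpentanoic acid (not isolated) | OC(=O)C[C@H](O)C(C)(C)O | intermediate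
15 | (4S)-4-hydroxy-5,5-dimethyloxolan-2-one | O=C1C[C@H](O)C(C)(C)O1 | intermediate
16 | (4S)-5,5-dimethyloxolane-2,4-diol (anomer mixture) | OC1C[C@H](O)C(C)(C)O1 | intermediate
17 | (4S)-5,5-dimethyl-2,4-bis(trimethylsilyloxy)oxolane (anomer mixture; not isolated) | C[Si](C)(C)OC1C[C@H](O[Si](C)(C)C)C(C)(C)O1 | intermediate
18 | silyl ketal: 7 with the isopropenyl replaced by 1-[(4S)-5,5-dimethyl-2,4-bis(trimethylsilyloxy)oxolan-2-yl]ethenyl (ketal carbon unassigned; not isolated) | C=C(C1(O[Si](C)(C)C)C[C@H](O[Si](C)(C)C)C(C)(C)O1)[C@@H]1C[C@@H]2O[C@]2(C)[C@H](OC(C)=O)[C@@H]1OC(=O)/C(C)=C\C | intermediate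
19 | (1S,2R,3R,4S,6S)-2-acetoxy-4-[(5S)-5,6-dihydroxy-6-methyl-3-oxohept-1-en-2-yl]-1-methyl-7-oxabicyclo[4.1.0]heptan-3-yl (2Z)-2-methylbut-2-enoate | C=C(C(=O)C[C@H](O)C(C)(C)O)[C@@H]1C[C@@H]2O[C@]2(C)[C@H](OC(C)=O)[C@@H]1OC(=O)/C(C)=C\C | intermediate
20 | (1S,2R,3R,4S,6S)-2-acetoxy-1-methyl-4-[(3S,5S)-3,5,6-trihydroxy-6-methylhept-1-en-2-yl]-7-oxabicyclo[4.1.0]heptan-3-yl (2Z)-2-methylbut-2-enoate | C=C([C@H](C[C@H](O)C(C)(C)O)O)[C@@H]1C[C@@H]2O[C@]2(C)[C@H](OC(C)=O)[C@@H]1OC(=O)/C(C)=C\C | intermediate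
21 | 10,11-O-phenylboronate of 20 (2-phenyl-1,3,2-dioxaborolane across C10/C11, C8–OH free; not isolated) | C=C([C@H](C[C@@H]1OB(c2ccccc2)OC1(C)C)O)[C@@H]1C[C@@H]2O[C@]2(C)[C@H](OC(C)=O)[C@@H]1OC(=O)/C(C)=C\C | intermediate
22 | 8-O-angelate of 21 (not isolated) | C=C([C@H](C[C@@H]1OB(c2ccccc2)OC1(C)C)OC(=O)/C(C)=C\C)[C@@H]1C[C@@H]2O[C@]2(C)[C@H](OC(C)=O)[C@@H]1OC(=O)/C(C)=C\C | intermediate
23 | CNP0221749.1, (1S,2R,3R,4S,6S)-2-acetoxy-4-[(3S,5S)-5,6-dihydroxy-6-methyl-3-{[(2Z)-2-methylbut-2-enoyl]oxy}hept-1-en-2-yl]-1-methyl-7-oxabicyclo[4.1.0]heptan-3-yl (2Z)-2-methylbut-2-enoate | C=C([C@H](C[C@H](O)C(C)(C)O)OC(=O)/C(C)=C\C)[C@@H]1C[C@@H]2O[C@]2(C)[C@H](OC(C)=O)[C@@H]1OC(=O)/C(C)=C\C | target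

## Step count and risks

Total step count: 13. Longest linear sequence: 10 steps from (R)-carvone (steps 1–7, then 11–13); the lactol 16 takes 3 steps (8–10) from L-malic acid.

**Step 11 (proposed new method) is the most likely to fail.** The hydrogen-atom abstraction may not be selective for the anomeric C–H, the triflate may simply be reduced, and the ring angelate could isomerise by energy transfer from the photocatalyst. The fallback uses known chemistry and sets out from 11 and 16. A stoichiometric Nozaki–Hiyama–Kishi coupling (CrCl2, NiCl2 catalyst, DMSO, rt), which tolerates free hydroxyls and engages the open hydroxy-aldehyde form of the lactol, gives the C8-epimeric allylic triols F1. Chemoselective allylic oxidation with MnO2 in CH2Cl2 then converges both epimers on enone 19, where the route is rejoined.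

**Step 7 is the second risk.** If the enolate of 9 equilibrates, C4 epimerises or the neighbouring angelate is lost by β-elimination. The fallback sets out from 9 and avoids enolates. Condensation with 1,2-bis(tert-butyldimethylsilyl)hydrazine (Sc(OTf)3 catalyst) gives the N-silyl hydrazone F2. Iodine and 1,1,3,3-tetramethylguanidine in THF at 0 °C (Barton iodination in the Myers variant) convert it into the alkenyl iodide F3. This iodide takes the place of 11 in the step 11 coupling, and the route is rejoined at 19.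

**Step 2 is the third risk.** The hindered α-ketol may eliminate (towards the aromatised phenol) or the product may epimerise at the acyloxy-bearing carbon under Mitsunobu conditions. The fallback sets out from 3. Tf2O and 2,6-lutidine in CH2Cl2 at −78 °C give the α-keto triflate F4. Displacement with caesium angelate (angelic acid, Cs2CO3, 18-crown-6, toluene/DMF, −20 °C) proceeds by SN2 with inversion and returns to the route at 4.

Further compounds
F1 | step 11 | C8-epimeric triols: (1S,2R,3R,4S,6S)-2-acetoxy-1-methyl-4-[(5S)-3,5,6-trihydroxy-6-methylhept-1-en-2-yl]-7-oxabicyclo[4.1.0]heptan-3-yl (2Z)-2-methylbut-2-enoate | C=C(C(O)C[C@H](O)C(C)(C)O)[C@@H]1C[C@@H]2O[C@]2(C)[C@H](OC(C)=O)[C@@H]1OC(=O)/C(C)=C\C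
F2 | step 7 | N-(tert-butyldimethylsilyl)hydrazone of ketone 9 | CC(=NN[Si](C)(C)C(C)(C)C)[C@@H]1C[C@@H]2O[C@]2(C)[C@H](OC(C)=O)[C@@H]1OC(=O)/C(C)=C\C
F3 | step 7 | (1S,2R,3R,4R,6S)-2-acetoxy-4-(1-iodoethenyl)-1-methyl-7-oxabicyclo[4.1.0]heptan-3-yl (2Z)-2-methylbut-2-enoate | C=C(I)[C@@H]1C[C@@H]2O[C@]2(C)[C@H](OC(C)=O)[C@@H]1OC(=O)/C(C)=C\C
F4 | step 2 | (1S,6S)-3-methyl-2-oxo-6-(prop-1-en-2-yl)cyclohex-3-en-1-yl trifluoromethanesulfonate | C=C(C)[C@@H]1CC=C(C)C(=O)[C@H]1OS(=O)(=O)C(F)(F)F
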